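The earlier runs and the new flask are calculated on assumed constants.

| flask | G | L | Q | time |
|---|---|---|---|---|
| elm | 0.400 M | 0.800 M | 0.0400 M |  |
| cedar | 0.160 M | 0.560 M | 0.0400 M |  |
| larch | 0.400 M | 0.800 M | 0.0600 M |  |
| alder | 0.400 M | 2.40 M | 0.0400 M |  |
| oak | 0.160 M | 0.320 M | 0.0400 M | 38 min |

- elm run (time / min: [E] / M): 2.9: 0.0053; 8.8: 0.0335; 17: 0.0745; 27: 0.1448; 38: 0.2227
- cedar run (time / min: [E] / M): 2.9: 0.0030; 8.8: 0.0074; 17: 0.0210; 27: 0.0315; 38: 0.0463
- larch run (time / min: [E] / M): 2.9: 0.0168; 8.8: 0.0474; 17: 0.1029; 27: 0.1803; 38: 0.2562
- alder run (time / min: [E] / M): 2.9: 0.0111; 8.8: 0.0722; 17: 0.2535; 27: 0.3753; 38: 0.3975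

(standard deviation of a reading: 0.002 M)

1. apparent order in [G] of the starting rate, round the charge of the elm run (the rate where two percent of its G have turned into E) (one fixed amount of E, the same in the runs compared)
2. apparent order in [Q] of the starting rate, round the charge of the elm run (the rate where two percent of its G have turned into E)
3. the cedar run starts with 0.240 M less of G and of L than the elm run, and with no E. Compared where both hold the same amount of G, once fifteen percent of what the cedar run was charged with has turned into E, is the cedar run faster, slower or alike (within a tenth)?
4. E in the oak run at 38 min, as a share of the G charged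

- Overall: G + L -> E, with Q as catalyst.
- Constant volume, constant temperature.
- The analysis sees a species whether free or bound.
- "The second partner" is L.
- An order is taken over about fifteen percent of the charge, up and down.

1. At 38 min I read c(E) = 0.2227 M in elm and 0.0463 M in cedar. Cedar is charged as elm stands once 0.240 M has reacted, with the same c(Q), but it holds no E. So cedar is the neighbour that tests what E does.

2. Over its last interval, elm makes E at 0.007082 M min⁻¹, at a mean c(E) of 0.184 M. From its first reading to its last, cedar makes E at 0.001234 M min⁻¹, at a mean c(E) of 0.0247 M. I divide each rate by c(G)c(L). This gives 0.0531 M⁻¹ min⁻¹ for elm and 0.0170 M⁻¹ min⁻¹ for cedar. Elm's quotient is larger than cedar's, so I read the reaction as autocatalysis: E speeds its own formation.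

3. A straight line through these two points has the slope 0.227 M⁻² min⁻¹. I take the symmetric case as the zero of my scale: the crossing amount, the c(E) at which the part of the quotient that grows with E equals the part present without E. From the two readings it comes to 0.0503 M, and it carries their scatter.

4. At the point asked, cedar holds 0.0240 M of E and elm holds 0.264 M. Cedar then has 0.136 M of G and elm has 0.136 M, and the two c(L) are equal as well, 0.536 M and 0.536 M. The rate ratio therefore reduces to (crossing amount + cedar's E)/(crossing amount + elm's E), which is 0.237. Cedar holds less E than elm, so I say cedar is slower.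

5. Both parts of the rate carry c(G), so I take an order of about 1 in G. I take the E readings of larch over elm at 8.8 min as a rough rate ratio, and this gives an order in Q of 0.856.

6. Oak differs from cedar in its c(L) alone. The E readings of alder over elm at 8.8 min, taken the same way, give an order in L of 0.699. Scaling cedar's last reading by it, I expect 19.6% in oak.

7. The forecast, which differs from my reckoning on Q and on oak, gives 1, 1.3, slower and 14%, on the ground that “The rate clearly speeds up as E builds, so E itself promotes the reaction.”

8. The flask gives 0.96, 0.79, slower and 21.2%.

    Q + G ⇌ QG, settled at all times (1.240 M⁻¹)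
    QG + L → E + Q + X (1.188 M⁻¹ min⁻¹)
    G + L + E → 2 E (0.2502 M⁻² min⁻¹)
    Q + L ⇌ QL, settled at all times (7.040 M⁻¹)

Oak at 38 min holds 21.2% of the G charged, less than the quarter of its G that cedar reaches at 33.4 min. That is 0.0339 M of E, below the crossing amount of 0.0503 M, which I read from elm and cedar, charged with more L than oak. For cedar against elm at the point asked, where c(G) and c(L) are equal, the crossing amount gives a rate ratio of 0.237, and the flask gives 0.24.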